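**Strategy**

The key step exploits the C4 carbonyl of ring C, which links C4a of ring A to C3 and has O1 on the neighbouring C8a. Ring C therefore falls apart into CO (C4 and its oxygen), phenylacetylene (C3, C2 and the phenyl group) and an ortho-iodophenol that already is ring A. One palladium-catalysed carbonylative annulation joins them, making C4a–C4, C4–C3 and O1–C2 and giving the protected flavone. The precursor is a 2-iodophenol with benzyloxy groups at its C3 and C5 and the benzyl-protected 2,3-dihydroxybenzyl group at its C4. Because that carbon is para to the free hydroxyl, the parent phenol is symmetric and its iodination is unambiguous. Enantioselective hydrogenation of C2=C3 then sets the 2S centre and hydrogenolysis frees the four phenols.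

Key step: step 6

Assumption: the (R,R) carbene precursor is written in step 7 as the antipode expected to give the 2S series; should it deliver 2R on this substrate, its (S,S) antipode is used and nothing else changes.

**Route**

Step 1
Reactants: 1 3',5'-bis(benzyloxy)acetophenone
Product: 2 2-[3,5-bis(benzyloxy)phenyl]-2-methyl-1,3-dioxolane
Conditions: ethylene glycol, TsOH·H2O (cat.), toluene, reflux, Dean–Stark
Reagents that add atoms: ethylene glycol, OCCO
Why: Acid-catalysed ketalisation with azeotropic removal of water masks the ketone against the organolithium of step 2, and the benzyl ethers are inert.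

Step 2
Reactants: 2 2-[3,5-bis(benzyloxy)phenyl]-2-methyl-1,3-dioxolane; 3 2,3-bis(benzyloxy)benzaldehyde
Product: 5 [2,6-bis(benzyloxy)-4-(2-methyl-1,3-dioxolan-2-yl)phenyl][2,3-bis(benzyloxy)phenyl]methanol (racemic), via aryllithium 4 (not isolated)
Conditions: n-BuLi, TMEDA, Et2O, 0 °C; then 3, −78 → 0 °C; H2O
Reagents that add atoms: none
Why: Directed ortho-metalation should remove the ring hydrogen flanked by both ether oxygens (Et2O at 0 °C keeps benzylic deprotonation slow), and the aryllithium adds 1,2 to the aldehyde; the carbinol centre forms racemic and is erased in step 3.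

Step 3
Reactants: 5 [2,6-bis(benzyloxy)-4-(2-methyl-1,3-dioxolan-2-yl)phenyl][2,3-bis(benzyloxy)phenyl]methanol
Product: 7 1-[3,5-bis(benzyloxy)-4-[2,3-bis(benzyloxy)benzyl]phenyl]ethanone, via diarylmethane ketal 6 (not isolated)
Conditions: Et3SiH, TFA, CH2Cl2, −20 → 0 °C; then 1 M HCl, THF, rt
Reagents that add atoms: water, O
Why: Ionic hydrogenation (Kursanov–Parnes reduction): the doubly benzylic, electron-rich carbinol ionises in TFA and the cation takes hydride from the silane, after which aqueous acid hydrolyses the dioxolane, while the aryl ketone and the benzyl ethers should survive at this temperature.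

Step 4
Reactants: 7 1-[3,5-bis(benzyloxy)-4-[2,3-bis(benzyloxy)benzyl]phenyl]ethanone
Product: 9 3,5-bis(benzyloxy)-4-[2,3-bis(benzyloxy)benzyl]phenol, via aryl acetate 8 (not isolated)
Conditions: mCPBA, TFA (1 equiv), CH2Cl2, 0 °C → rt; aq. Na2S2O3 wash; then K2CO3, MeOH–THF, rt
Reagents that add atoms: mCPBA, OOC(=O)c1cccc(Cl)c1
Why: Baeyer–Villiger oxidation of an aryl methyl ketone proceeds with migration of the aryl group, and mild base methanolysis of the resulting aryl acetate should release the symmetric phenol once the peracid has been destroyed.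

Step 5
Reactants: 9 3,5-bis(benzyloxy)-4-[2,3-bis(benzyloxy)benzyl]phenol
Product: 10 3,5-bis(benzyloxy)-4-[2,3-bis(benzyloxy)benzyl]-2-iodophenol
Conditions: NIS (1.0 equiv), CH2Cl2, −20 → 0 °C, dark
Reagents that add atoms: N-iodosuccinimide, O=C1CCC(=O)N1I
Why: Electrophilic aromatic iodination of a phloroglucinol-type phenol whose para position is blocked and whose two ortho positions are equivalent, so one equivalent of reagent at low temperature should give a single mono-iodide and leave the less activated rings alone.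

Step 6
Reactants: 10 3,5-bis(benzyloxy)-4-[2,3-bis(benzyloxy)benzyl]-2-iodophenol; 11 phenylacetylene
Product: 14 5,7-bis(benzyloxy)-6-[2,3-bis(benzyloxy)benzyl]flavone, via ynone 12 (not isolated), via enaminone 13 (not isolated)
Conditions: PdCl2(PPh3)2 (5 mol %), CO (20 bar), Et2NH, 120 °C
Reagents that add atoms: carbon monoxide, [C-]#[O+]
Why: Zerovalent palladium formed in situ from PdCl2(PPh3)2 inserts into the carbon–iodine bond at C4a, CO insertion gives an aroylpalladium species, and coupling with the acetylide generated from 11 and the amine forges C4a–C4 and C4–C3 to give ynone 12. Et2NH adds to the ynone to give enaminone 13, whose C2 is then attacked by O1 with loss of the amine, so ring C closes in a net 6-endo-dig oxa-Michael sense and O1–C2 is formed. The closest known reaction type is the palladium-catalysed carbonylative annulation of ortho-iodophenols with terminal alkynes to flavones. No stereocentre is formed. Two selectivities are needed: CO insertion before alkyne coupling, favoured by the CO pressure and by the two ortho substituents on the arylpalladium, and six- over five-membered closure, secured by the secondary amine because the enaminone can only be attacked at C2. The position of the benzyl group is not at stake, since O1 is the only free phenol and it is para to the benzyl-bearing carbon, so only the 6-substituted flavone can arise.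

Step 7
Reactants: 14 5,7-bis(benzyloxy)-6-[2,3-bis(benzyloxy)benzyl]flavone
Product: 16 (2S)-5,7-bis(benzyloxy)-6-[2,3-bis(benzyloxy)benzyl]flavanone, via flavan-4-ol 15 (not isolated)
Conditions: Ru(cod)(2-methylallyl)2 (5 mol %), 1,3-bis[(R)-1-(naphthalen-1-yl)ethyl]-4,5-dihydroimidazolium tetrafluoroborate [(R,R)-SINpEt·HBF4] (10 mol %), KOtBu (12 mol %), H2 (120 bar), toluene, rt; then Dess–Martin periodinane, NaHCO3, CH2Cl2, rt
Reagents that add atoms: none
Why: Ruthenium–N-heterocyclic carbene catalysed asymmetric hydrogenation of the flavone C2=C3 bond, in which the C2-symmetric carbene on ruthenium selects the face of the alkene so that C2 becomes S; the part of the material over-reduced to flavan-4-ol 15 is returned to the ketone by Dess–Martin oxidation without touching C2, and benzyl ethers should be inert to this homogeneous catalyst.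

Step 8
Reactants: 16 (2S)-5,7-bis(benzyloxy)-6-[2,3-bis(benzyloxy)benzyl]flavanone
Product: 17 (2S)-6-(2,3-dihydroxybenzyl)-5,7-dihydroxyflavanone
Conditions: H2 (1 bar), 10% Pd/C, EtOAc–MeOH, rt, stopped after uptake of four equivalents
Reagents that add atoms: none
Why: Hydrogenolysis of the four benzyl ethers over Pd/C runs under neutral conditions, so the base-labile C2 centre should not be scrambled and the diarylmethane and ring C should survive if the reaction is stopped at full debenzylation.

**Compound list**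

1 | 3',5'-bis(benzyloxy)acetophenone | CC(=O)c1cc(OCc2ccccc2)cc(OCc2ccccc2)c1 | starting material
2 | 2-[3,5-bis(benzyloxy)phenyl]-2-methyl-1,3-dioxolane | CC1(OCCO1)c1cc(OCc2ccccc2)cc(OCc2ccccc2)c1 | intermediate
3 | 2,3-bis(benzyloxy)benzaldehyde | O=Cc1cccc(OCc2ccccc2)c1OCc1ccccc1 | starting material
4 | [2,6-bis(benzyloxy)-4-(2-methyl-1,3-dioxolan-2-yl)phenyl]lithium (not isolated) | [Li]c1c(OCc2ccccc2)cc(cc1OCc1ccccc1)C1(C)OCCO1 | intermediate
5 | [2,6-bis(benzyloxy)-4-(2-methyl-1,3-dioxolan-2-yl)phenyl][2,3-bis(benzyloxy)phenyl]methanol, racemic | OC(c1cccc(OCc2ccccc2)c1OCc1ccccc1)c1c(OCc2ccccc2)cc(cc1OCc1ccccc1)C1(C)OCCO1 | intermediate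
6 | 2-[3,5-bis(benzyloxy)-4-[2,3-bis(benzyloxy)benzyl]phenyl]-2-methyl-1,3-dioxolane (not isolated) | CC1(OCCO1)c1cc(OCc2ccccc2)c(Cc2cccc(OCc3ccccc3)c2OCc2ccccc2)c(OCc2ccccc2)c1 | intermediate
7 | 1-[3,5-bis(benzyloxy)-4-[2,3-bis(benzyloxy)benzyl]phenyl]ethanone | CC(=O)c1cc(OCc2ccccc2)c(Cc2cccc(OCc3ccccc3)c2OCc2ccccc2)c(OCc2ccccc2)c1 | intermediate
8 | 3,5-bis(benzyloxy)-4-[2,3-bis(benzyloxy)benzyl]phenyl acetate (not isolated) | CC(=O)Oc1cc(OCc2ccccc2)c(Cc2cccc(OCc3ccccc3)c2OCc2ccccc2)c(OCc2ccccc2)c1 | intermediate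
9 | 3,5-bis(benzyloxy)-4-[2,3-bis(benzyloxy)benzyl]phenol | Oc1cc(OCc2ccccc2)c(Cc2cccc(OCc3ccccc3)c2OCc2ccccc2)c(OCc2ccccc2)c1 | intermediate
10 | 3,5-bis(benzyloxy)-4-[2,3-bis(benzyloxy)benzyl]-2-iodophenol | Oc1cc(OCc2ccccc2)c(Cc2cccc(OCc3ccccc3)c2OCc2ccccc2)c(OCc2ccccc2)c1I | intermediate
11 | phenylacetylene | C#Cc1ccccc1 | starting material
12 | 1-[4,6-bis(benzyloxy)-5-[2,3-bis(benzyloxy)benzyl]-2-hydroxyphenyl]-3-phenylprop-2-yn-1-one (not isolated) | O=C(C#Cc1ccccc1)c1c(O)cc(OCc2ccccc2)c(Cc2cccc(OCc3ccccc3)c2OCc2ccccc2)c1OCc1ccccc1 | intermediate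
13 | (E)-1-[4,6-bis(benzyloxy)-5-[2,3-bis(benzyloxy)benzyl]-2-hydroxyphenyl]-3-(diethylamino)-3-phenylprop-2-en-1-one (not isolated; geometry assumed, without consequence) | CCN(CC)/C(c1ccccc1)=C/C(=O)c1c(O)cc(OCc2ccccc2)c(Cc2cccc(OCc3ccccc3)c2OCc2ccccc2)c1OCc1ccccc1 | intermediate
14 | 5,7-bis(benzyloxy)-6-[2,3-bis(benzyloxy)benzyl]flavone | O=c1cc(-c2ccccc2)oc2cc(OCc3ccccc3)c(Cc3cccc(OCc4ccccc4)c3OCc3ccccc3)c(OCc3ccccc3)c12 | intermediate
15 | (2S)-5,7-bis(benzyloxy)-6-[2,3-bis(benzyloxy)benzyl]flavan-4-ol (not isolated; C4 epimers, formed from part of the material) | OC1C[C@@H](c2ccccc2)Oc2cc(OCc3ccccc3)c(Cc3cccc(OCc4ccccc4)c3OCc3ccccc3)c(OCc3ccccc3)c21 | intermediate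
16 | (2S)-5,7-bis(benzyloxy)-6-[2,3-bis(benzyloxy)benzyl]flavanone | O=C1C[C@@H](c2ccccc2)Oc2cc(OCc3ccccc3)c(Cc3cccc(OCc4ccccc4)c3OCc3ccccc3)c(OCc3ccccc3)c21 | intermediate
17 | (2S)-6-(2,3-dihydroxybenzyl)-5,7-dihydroxyflavanone | O=C1C[C@@H](c2ccccc2)Oc2cc(O)c(Cc3cccc(O)c3O)c(O)c21 | target

**Step count**

Total steps: 8. Longest linear sequence: 8 steps (1 to 17); compounds 3 and 11 are bought.

**Steps most likely to fail**

Step 2. The base may remove a benzylic hydrogen of a benzyl ether instead of the ring hydrogen, and the resulting carbanion may rearrange (Wittig rearrangement), so that ring lithiation stays incomplete. The fallback sets out from ketal 2 and aldehyde 3 and comes back at ketone 7; it moves the metalation to a substrate without benzylic ether hydrogens on ring A. Hydrogenolysis of 2 (H2, Pd/C, EtOAc, trace Et3N) gives 5-(2-methyl-1,3-dioxolan-2-yl)benzene-1,3-diol F1, which MOMCl and i-Pr2NEt convert into 2-[3,5-bis(methoxymethoxy)phenyl]-2-methyl-1,3-dioxolane F2. Aldehyde 3 is reduced with NaBH4 to [2,3-bis(benzyloxy)phenyl]methanol F3 and brominated with PBr3 to 2,3-bis(benzyloxy)benzyl bromide F4. Lithiation of F2 between the two acetal ethers (n-BuLi, THF, 0 °C) gives [4-(2-methyl-1,3-dioxolan-2-yl)-2,6-bis(methoxymethoxy)phenyl]lithium F5, which is alkylated with F4 in the presence of CuI to 2-[4-[2,3-bis(benzyloxy)benzyl]-3,5-bis(methoxymethoxy)phenyl]-2-methyl-1,3-dioxolane F6. Aqueous HCl in MeOH–THF removes both acetal ethers and the ketal to give 1-[4-[2,3-bis(benzyloxy)benzyl]-3,5-dihydroxyphenyl]ethanone F7, and BnBr with K2CO3 in DMF returns ketone 7.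

Step 6. The arylpalladium may couple with the alkyne before it takes up CO (leading on to a benzofuran), the aroylpalladium may be intercepted by the amine, or oxidative addition at the hindered, electron-rich carbon–iodine bond may be slow. The fallback sets out from iodophenol 10 and comes back at ynone 12; it builds the same ynone by organolithium acylation instead of carbonylation. Compound 10 is protected (MOMCl, i-Pr2NEt) as 1,5-bis(benzyloxy)-2-[2,3-bis(benzyloxy)benzyl]-4-iodo-3-(methoxymethoxy)benzene F8. Iodine–lithium exchange (n-BuLi, THF, −78 °C) gives [2,4-bis(benzyloxy)-3-[2,3-bis(benzyloxy)benzyl]-6-(methoxymethoxy)phenyl]lithium F9. Acylation with N-methoxy-N-methyl-3-phenylpropiolamide gives 1-[4,6-bis(benzyloxy)-5-[2,3-bis(benzyloxy)benzyl]-2-(methoxymethoxy)phenyl]-3-phenylprop-2-yn-1-one F10. HCl in MeOH removes the acetal and liberates ynone 12, which Et2NH in EtOH closes to flavone 14 through enaminone 13 as in step 6.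

Step 7. Facial discrimination may be insufficient, turnover may stall on the heavily substituted flavone, or over-reduction may take material beyond what the re-oxidation returns. The fallback sets out from flavone 14 and comes back at flavanone 16; it replaces enantioselective hydrogenation by racemic reduction and kinetic resolution. Conjugate reduction with LiBH(s-Bu)3 (THF, −78 °C) gives racemic 5,7-bis(benzyloxy)-6-[2,3-bis(benzyloxy)benzyl]flavanone F11. Asymmetric transfer hydrogenation with the enantiomer of RuCl(p-cymene)(TsDPEN) that reduces the 2R ketone faster (HCO2H–Et3N) converts that enantiomer into (2R,4R)-5,7-bis(benzyloxy)-6-[2,3-bis(benzyloxy)benzyl]flavan-4-ol F12 and leaves (2S)-ketone 16. At most half of the material can be carried on this way.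

**Further compounds**

F1 | step 2 | 5-(2-methyl-1,3-dioxolan-2-yl)benzene-1,3-diol | CC1(OCCO1)c1cc(O)cc(O)c1
F2 | step 2 | 2-[3,5-bis(methoxymethoxy)phenyl]-2-methyl-1,3-dioxolane | CC1(OCCO1)c1cc(OCOC)cc(OCOC)c1
F3 | step 2 | [2,3-bis(benzyloxy)phenyl]methanol | OCc1cccc(OCc2ccccc2)c1OCc1ccccc1
F4 | step 2 | 2,3-bis(benzyloxy)benzyl bromide | BrCc1cccc(OCc2ccccc2)c1OCc1ccccc1
F5 | step 2 | [4-(2-methyl-1,3-dioxolan-2-yl)-2,6-bis(methoxymethoxy)phenyl]lithium | CC1(OCCO1)c1cc(OCOC)c([Li])c(OCOC)c1
F6 | step 2 | 2-[4-[2,3-bis(benzyloxy)benzyl]-3,5-bis(methoxymethoxy)phenyl]-2-methyl-1,3-dioxolane | CC1(OCCO1)c1cc(OCOC)c(Cc2cccc(OCc3ccccc3)c2OCc2ccccc2)c(OCOC)c1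
F7 | step 2 | 1-[4-[2,3-bis(benzyloxy)benzyl]-3,5-dihydroxyphenyl]ethanone | CC(=O)c1cc(O)c(Cc2cccc(OCc3ccccc3)c2OCc2ccccc2)c(O)c1
F8 | step 6 | 1,5-bis(benzyloxy)-2-[2,3-bis(benzyloxy)benzyl]-4-iodo-3-(methoxymethoxy)benzene | COCOc1cc(OCc2ccccc2)c(Cc2cccc(OCc3ccccc3)c2OCc2ccccc2)c(OCc2ccccc2)c1I
F9 | step 6 | [2,4-bis(benzyloxy)-3-[2,3-bis(benzyloxy)benzyl]-6-(methoxymethoxy)phenyl]lithium | COCOc1cc(OCc2ccccc2)c(Cc2cccc(OCc3ccccc3)c2OCc2ccccc2)c(OCc2ccccc2)c1[Li]
F10 | step 6 | 1-[4,6-bis(benzyloxy)-5-[2,3-bis(benzyloxy)benzyl]-2-(methoxymethoxy)phenyl]-3-phenylprop-2-yn-1-one | COCOc1cc(OCc2ccccc2)c(Cc2cccc(OCc3ccccc3)c2OCc2ccccc2)c(OCc2ccccc2)c1C(=O)C#Cc1ccccc1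
F11 | step 7 | racemic 5,7-bis(benzyloxy)-6-[2,3-bis(benzyloxy)benzyl]flavanone | O=C1CC(c2ccccc2)Oc2cc(OCc3ccccc3)c(Cc3cccc(OCc4ccccc4)c3OCc3ccccc3)c(OCc3ccccc3)c21
F12 | step 7 | (2R,4R)-5,7-bis(benzyloxy)-6-[2,3-bis(benzyloxy)benzyl]flavan-4-ol | O[C@@H]1C[C@H](c2ccccc2)Oc2cc(OCc3ccccc3)c(Cc3cccc(OCc4ccccc4)c3OCc3ccccc3)c(OCc3ccccc3)c21
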